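The piperidine ring (ring A) is formed by a tethered zwitterionic aza-Claisen rearrangement. The feature exploited is the bridged ring A/ring B core: quaternary C6 sits allylic to the nitrogen once C4 of its side chain is bonded to N, i.e. in a spiro 1,2,3,6-tetrahydropyridine (ring T: N, C22, C21, C6=C5, C4) on the diquinane (rings C and D). The C12 butanoic acid chain, activated as its acid fluoride, acylates the ring nitrogen (N–C25) and the ammonium enolate shifts [3,3] (C9–C6): one operation gives lactam ring A and cycloheptene ring B, opens ring T and sets C6 and C9 from C21. The expelled vinyl group is then extended by cross-metathesis.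

Key step: step 14

Remarks.
- Numbering: atom numbers follow the target SMILES from left to right, heteroatoms counted. C1–C5 is the hydroxypentyl chain (C3 carbinol); C6 is the quaternary carbon bearing C7H2OH; C9 is the ring-fusion CH; then C10, C11, C12=C13, C14, C15, C16, C17 (bearing C18H2OH), C20, C21 (spiro quaternary), C22 (its NCH2), N23 (methyl C24) and C25 (NCH2 on C9).
- Rings: ring A is the piperidine (N23, C25, C9, C6, C21, C22); ring B the cycloheptene (C6, C9–C13, C21); ring C the cyclopentene (C12–C16); ring D the cyclopentane (C13, C14, C17, C20, C21); ring T the temporary tetrahydropyridine (N23, C22, C21, C6, C5, C4).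
- Faces of ring D: the α face carries C22 and 14-H; the β face carries C6, C15 and C18.
- The ring-T carbon C4 is sacrificial and leaves as ethene in step 15; C1–C4 of the target come from ethyl vinyl ketone.
- Assumption: the antipode of the phase-transfer catalyst (step 1) and of BINAP (step 9) that gives the stated configuration is fixed by a short screen; both antipodes of each are commercial.

Step 1
Reactants: 1 1-tert-butyl 3-methyl 4-oxopiperidine-1,3-dicarboxylate; 2 2,3-dibromoprop-1-ene
Product: 3 1-tert-butyl 3-methyl (3R)-3-(2-bromoprop-2-en-1-yl)-4-oxopiperidine-1,3-dicarboxylate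
Conditions: 2 (1.2 equiv), (S,S)-3,4,5-trifluorophenyl-NAS bromide (chiral spiro binaphthyl ammonium bromide, 2 mol %), Cs2CO3, toluene, −20 °C
Reagents that add atoms: 2,3-dibromoprop-1-ene (compound 2), C=C(Br)CBr
Why: Asymmetric phase-transfer C-alkylation of the β-keto ester enolate, in which the chiral ammonium ion pair shields one enolate face and so sets the quaternary C21 (3R).

Step 2
Reactants: 3 1-tert-butyl 3-methyl (3R)-3-(2-bromoprop-2-en-1-yl)-4-oxopiperidine-1,3-dicarboxylate; 4 tributyl(ethenyl)stannane
Product: 5 1-tert-butyl 3-methyl (3R)-3-(2-methylidenebut-3-en-1-yl)-4-oxopiperidine-1,3-dicarboxylate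
Conditions: 4, Pd(PPh3)4 (5 mol %), toluene, 100 °C
Reagents that add atoms: tributyl(ethenyl)stannane (compound 4), C=C[Sn](CCCC)(CCCC)CCCC
Why: Stille coupling of the 1,1-disubstituted alkenyl bromide with the vinylstannane under neutral conditions gives the 2-substituted butadiene (C18=C17–C14=C15) without touching the base-sensitive quaternary β-keto ester.

Step 3
Reactants: 5 1-tert-butyl 3-methyl (3R)-3-(2-methylidenebut-3-en-1-yl)-4-oxopiperidine-1,3-dicarboxylate
Product: 6 1-tert-butyl 3-methyl (3R)-3-(2-methylidenebut-3-en-1-yl)-4-[(trifluoromethanesulfonyl)oxy]-3,6-dihydro-2H-pyridine-1,3-dicarboxylate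
Conditions: KN(SiMe3)2, THF, −78 °C; N-phenylbis(trifluoromethanesulfonimide)
Reagents that add atoms: N-phenylbis(trifluoromethanesulfonimide), O=S(=O)(N(c1ccccc1)S(=O)(=O)C(F)(F)F)C(F)(F)F
Why: Enol triflate formation is regiodefined because the ketone can enolise only toward C5 (C21 is quaternary), which places the ring-T double bond at C5=C6.

Step 4
Reactants: 6 1-tert-butyl 3-methyl (3R)-3-(2-methylidenebut-3-en-1-yl)-4-[(trifluoromethanesulfonyl)oxy]-3,6-dihydro-2H-pyridine-1,3-dicarboxylate; 7 potassium [(benzyloxy)methyl]trifluoroborate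
Product: 8 1-tert-butyl 3-methyl (3S)-4-[(benzyloxy)methyl]-3-(2-methylidenebut-3-en-1-yl)-3,6-dihydro-2H-pyridine-1,3-dicarboxylate
Conditions: 7, Pd(OAc)2, RuPhos, Cs2CO3, dioxane/H2O, 90 °C
Reagents that add atoms: potassium [(benzyloxy)methyl]trifluoroborate (compound 7), [K+].F[B-](F)(F)COCc1ccccc1
Why: Suzuki–Miyaura sp2–sp3 coupling of the alkenyl triflate with the alkoxymethyltrifluoroborate installs C7 as its benzyl ether (the descriptor changes by priority only).

Step 5
Reactants: 8 1-tert-butyl 3-methyl (3S)-4-[(benzyloxy)methyl]-3-(2-methylidenebut-3-en-1-yl)-3,6-dihydro-2H-pyridine-1,3-dicarboxylate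
Product: 9 [(3S)-4-[(benzyloxy)methyl]-1-methyl-3-(2-methylidenebut-3-en-1-yl)-1,2,3,6-tetrahydropyridin-3-yl]methanol
Conditions: LiAlH4, THF, 0 °C to reflux
Reagents that add atoms: none
Why: Hydride reduction converts the neopentyl ester into C13H2OH and the Boc carbamate into the N-methyl group in one operation, leaving the ether and the alkenes untouched.

Step 6
Reactants: 9 [(3S)-4-[(benzyloxy)methyl]-1-methyl-3-(2-methylidenebut-3-en-1-yl)-1,2,3,6-tetrahydropyridin-3-yl]methanol
Product: 10 (3S)-4-[(benzyloxy)methyl]-1-methyl-3-(2-methylidenebut-3-en-1-yl)-1,2,3,6-tetrahydropyridine-3-carbaldehyde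
Conditions: (COCl)2, DMSO, CH2Cl2, −78 °C; Et3N
Reagents that add atoms: none
Why: Swern oxidation gives the aldehyde, which cannot epimerise (α-quaternary) and is compatible with the tertiary amine.

Step 7
Reactants: 10 (3S)-4-[(benzyloxy)methyl]-1-methyl-3-(2-methylidenebut-3-en-1-yl)-1,2,3,6-tetrahydropyridine-3-carbaldehyde
Product: 11 (3S)-4-[(benzyloxy)methyl]-3-ethynyl-1-methyl-3-(2-methylidenebut-3-en-1-yl)-1,2,3,6-tetrahydropyridine
Conditions: dimethyl (1-diazo-2-oxopropyl)phosphonate, K2CO3, MeOH, 0 °C to rt
Reagents that add atoms: dimethyl (1-diazo-2-oxopropyl)phosphonate, COP(=O)(OC)C(=[N+]=[N-])C(C)=O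
Why: Ohira–Bestmann (Seyferth–Gilbert) homologation turns the non-enolisable aldehyde into the terminal alkyne C13≡C12 under mild base.

Step 8
Reactants: 11 (3S)-4-[(benzyloxy)methyl]-3-ethynyl-1-methyl-3-(2-methylidenebut-3-en-1-yl)-1,2,3,6-tetrahydropyridine; 12 4-bromo-1,1,1-trimethoxybutane
Product: 15 methyl 6-[(3S)-4-[(benzyloxy)methyl]-1-methyl-3-(2-methylidenebut-3-en-1-yl)-1,2,3,6-tetrahydropyridin-3-yl]hex-5-ynoate, via lithium acetylide 13 (not isolated), via ortho ester 14 (not isolated)
Conditions: n-BuLi, THF, −78 °C; 12, DMPU, −78 °C to rt; then aqueous citric acid, rt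
Reagents that add atoms: 4-bromo-1,1,1-trimethoxybutane (compound 12), COC(OC)(OC)CCCBr; water, O
Why: Acetylide alkylation with the ortho-ester-masked 4-bromobutanoate (an ester would be attacked) attaches C11–C10–C9–C25, and mild acid then releases the methyl ester.

Step 9
Reactants: 15 methyl 6-[(3S)-4-[(benzyloxy)methyl]-1-methyl-3-(2-methylidenebut-3-en-1-yl)-1,2,3,6-tetrahydropyridin-3-yl]hex-5-ynoate
Product: 16 (14S,21S)-spiro dienone ester: ring C/ring D bicyclo[3.3.0]oct-1-en-3-one spiro-fused at C21 to ring T; C16 ketone; C17 exocyclic methylene; methyl butanoate chain on C12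
Conditions: [Rh(CO)2Cl]2 (5 mol %), BINAP (antipode per the assumption), AgOSO2CF3, CO (1 atm), THF, 70 °C
Reagents that add atoms: carbon monoxide, [C-]#[O+]
Why: Intramolecular Pauson–Khand [2+2+1] cycloaddition of the alkyne, the monosubstituted alkene of the diene and CO builds rings C and D at once, and C14 is set under catalyst control by the chiral Rh–BINAP complex (C15 on the face of the C6 arm), the remote spiro centre exerting little bias.

Step 10
Reactants: 16 (14S,21S)-spiro dienone ester
Product: 18 (14S,17S,21S)-diol: C18 primary alcohol on the β face; C16 allylic alcohol as a mixture of epimers, via bis-borane adduct 17 (not isolated)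
Conditions: 9-BBN (3 equiv), THF, 0 °C to rt; then NaBO3·4H2O, H2O, rt
Reagents that add atoms: sodium perborate, [Na+].[O-]OB=O
Why: Hydroboration–oxidation with 9-BBN adds anti-Markovnikov to the exocyclic C17=C18 alkene from the convex α face (away from C15 and the benzyloxymethyl-bearing C6 arm), which places C18 cis to C15 and C6, while the same reagent reduces the enone carbonyl 1,2 to a carbinol that is removed in step 12.

Step 11
Reactants: 18 (14S,17S,21S)-diol
Product: 19 (14S,17S,21S)-C18 pivalate with free C16 allylic alcohol (epimers)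
Conditions: pivaloyl chloride (1.05 equiv), pyridine, CH2Cl2, −20 °C
Reagents that add atoms: pivaloyl chloride, CC(C)(C)C(Cl)=O
Why: Selective acylation of the primary over the hindered secondary allylic alcohol gives a pivalate that survives steps 12–17 and is cleaved in the final reduction.

Step 12
Reactants: 19 (14S,17S,21S)-C18 pivalate with free C16 allylic alcohol
Product: 20 (14S,17S,21S)-amino ester: ring C deoxygenated at C16; C12=C13 alkene; methyl butanoate chain on C12
Conditions: Et3SiH, CF3CO2H, CH2Cl2, −20 °C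
Reagents that add atoms: none
Why: Ionic deoxygenation, in which acid ionises the allylic alcohol to the C16–C12–C13 allyl cation and the silane delivers hydride to the less hindered secondary terminus C16, retains the tetrasubstituted C12=C13 alkene while the protonated amine deactivates the ring-T alkene.

Step 13
Reactants: 20 (14S,17S,21S)-amino ester
Product: 21 (14S,17S,21S)-amino acid: 4-(C12-yl)butanoic acid carrying ring T; C7 benzyl ether; C18 pivalate
Conditions: LiOH, THF/MeOH/H2O, rt; then AcOH to pH 7
Reagents that add atoms: lithium hydroxide, [Li+].[OH-]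
Why: Saponification of the unhindered methyl ester is much faster than that of the pivalate and gives the zwitterionic amino acid.

Step 14
Reactants: 21 (14S,17S,21S)-amino acid
Product: 24 (6S,9R,14S,17S,21S)-vinyl lactam: rings A–D complete; C25 lactam carbonyl; C6 bearing vinyl (C5=C4) and C7H2OBn; C18 pivalate, via acid fluoride 22 (not isolated), via acylammonium enolate 23 (not isolated)
Conditions: cyanuric fluoride, pyridine, CH2Cl2, −15 °C; then syringe-pump addition to AlMe3, K2CO3, CHCl3, 0 °C to rt (2 mM)
Reagents that add atoms: none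
Why: Proposed new method: the acid fluoride acylates the ring nitrogen through a nine-membered acylammonium, which is enolised to 23 and then undergoes a charge-accelerated [3,3] shift across the endocyclic allylamine N–C4–C5=C6, forming C9–C6 as N–C4 breaks; the closest known reaction type is the zwitterionic (ketene, Belluš–Claisen-type) aza-Claisen rearrangement of tertiary allylic amines with acid fluorides, established for N-allyl and 2-vinyl azacycles but not for a tethered acyl donor. Ring A (δ-lactam N23/C25/C9/C6/C21/C22) closes by the sigmatropic C9–C6 bond through a boat, bicyclo[2.2.2]-like array, and ring B arises from the same bond as a transannular contraction of the nine-membered acylammonium ring, itself closed by exo attack of N on the acyl fluoride. C6 is controlled by the tether: the enolate is anchored through C12=C13 to C21 and can reach only the face of C6 syn to C13, which places C7 over ring B and the departing C5=C4 vinyl group over ring A. C9 is fixed as the second bridgehead, because only the enolate orientation with C10 directed toward C13 can close. The step needs intramolecular N-acylation to outrun oligomerisation and the [3,3] shift to outrun dealkylative opening of the acylammonium; the cis disposition of C11 and C21 on the cyclopentene, the quaternary C21, high dilution and the non-nucleophilic fluoride/aluminate counter-ion secure this.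

Step 15
Reactants: 24 (6S,9R,14S,17S,21S)-vinyl lactam; 25 pent-1-en-3-one
Product: 26 (6S,9R,14S,17S,21S)-(E)-enone lactam: C6–C5H=C4H–C3(=O)–C2H2–C1H3
Conditions: 25 (5 equiv), second-generation Hoveyda–Grubbs catalyst (10 mol %), toluene, 80 °C
Reagents that add atoms: pent-1-en-3-one (compound 25), C=CC(=O)CC
Why: Olefin cross-metathesis of the vinyl group on a quaternary carbon (no homodimerisation) with the electron-poor enone partner gives the E-enone and installs C1–C4, the tetrasubstituted C12=C13 alkene being inert.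

Step 16
Reactants: 26 (6S,9R,14S,17S,21S)-(E)-enone lactam
Product: 27 (3S,6S,9R,14S,17S,21S)-(E)-allylic alcohol lactam
Conditions: (R)-2-methyl-CBS-oxazaborolidine, catecholborane, toluene, −78 °C
Reagents that add atoms: none
Why: Corey–Bakshi–Shibata reduction, in which the oxazaborolidine differentiates the bulky alkenyl from the ethyl substituent, sets C3 as S (reagent control) without reducing the lactam or the pivalate.

Step 17
Reactants: 27 (3S,6S,9R,14S,17S,21S)-(E)-allylic alcohol lactam
Product: 28 (3S,6S,9R,14S,17S,21S)-dihydroxy lactam: C3 and C7 alcohols free; C18 pivalate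
Conditions: H2 (1 atm), Pd/C, EtOAc/EtOH, rt
Reagents that add atoms: none
Why: Heterogeneous hydrogenation saturates the disubstituted C4=C5 alkene and cleaves the benzyl ether, while the buried tetrasubstituted C12=C13 alkene is not reduced.

Step 18
Reactants: 28 (3S,6S,9R,14S,17S,21S)-dihydroxy lactam
Product: 29 CNP0221997.1 (target; 3S,6S,9R,14S,17S,21S)
Conditions: LiAlH4, THF, reflux
Reagents that add atoms: none
Why: Hydride reduction converts the lactam carbonyl into C25H2 (tertiary N-methyl amine) and cleaves the pivalate to C18H2OH without affecting any stereocentre.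

Compound list
1 | 1-tert-butyl 3-methyl 4-oxopiperidine-1,3-dicarboxylate | COC(=O)C1CN(C(=O)OC(C)(C)C)CCC1=O | starting material
2 | 2,3-dibromoprop-1-ene | C=C(Br)CBr | starting material
3 | 1-tert-butyl 3-methyl (3R)-3-(2-bromoprop-2-en-1-yl)-4-oxopiperidine-1,3-dicarboxylate | C=C(Br)C[C@]1(C(=O)OC)C(=O)CCN(C(=O)OC(C)(C)C)C1 | intermediate
4 | tributyl(ethenyl)stannane | C=C[Sn](CCCC)(CCCC)CCCC | starting material
5 | 1-tert-butyl 3-methyl (3R)-3-(2-methylidenebut-3-en-1-yl)-4-oxopiperidine-1,3-dicarboxylate | C=CC(=C)C[C@]1(C(=O)OC)C(=O)CCN(C(=O)OC(C)(C)C)C1 | intermediate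
6 | 1-tert-butyl 3-methyl (3R)-3-(2-methylidenebut-3-en-1-yl)-4-[(trifluoromethanesulfonyl)oxy]-3,6-dihydro-2H-pyridine-1,3-dicarboxylate | C=CC(=C)C[C@]1(C(=O)OC)C(OS(=O)(=O)C(F)(F)F)=CCN(C(=O)OC(C)(C)C)C1 | intermediate
7 | potassium [(benzyloxy)methyl]trifluoroborate | [K+].F[B-](F)(F)COCc1ccccc1 | starting material
8 | 1-tert-butyl 3-methyl (3S)-4-[(benzyloxy)methyl]-3-(2-methylidenebut-3-en-1-yl)-3,6-dihydro-2H-pyridine-1,3-dicarboxylate | C=CC(=C)C[C@]1(C(=O)OC)C(COCc2ccccc2)=CCN(C(=O)OC(C)(C)C)C1 | intermediate
9 | [(3S)-4-[(benzyloxy)methyl]-1-methyl-3-(2-methylidenebut-3-en-1-yl)-1,2,3,6-tetrahydropyridin-3-yl]methanol | C=CC(=C)C[C@]1(CO)C(COCc2ccccc2)=CCN(C)C1 | intermediate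
10 | (3S)-4-[(benzyloxy)methyl]-1-methyl-3-(2-methylidenebut-3-en-1-yl)-1,2,3,6-tetrahydropyridine-3-carbaldehyde | C=CC(=C)C[C@]1(C=O)C(COCc2ccccc2)=CCN(C)C1 | intermediate
11 | (3S)-4-[(benzyloxy)methyl]-3-ethynyl-1-methyl-3-(2-methylidenebut-3-en-1-yl)-1,2,3,6-tetrahydropyridine | C=CC(=C)C[C@]1(C#C)C(COCc2ccccc2)=CCN(C)C1 | intermediate
12 | 4-bromo-1,1,1-trimethoxybutane (trimethyl 4-bromoorthobutyrate) | COC(OC)(OC)CCCBr | starting material
13 | lithium acetylide of 11 | C=CC(=C)C[C@]1(C#[C-])C(COCc2ccccc2)=CCN(C)C1.[Li+] | intermediate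
14 | ortho ester: (3S)-4-[(benzyloxy)methyl]-1-methyl-3-(2-methylidenebut-3-en-1-yl)-3-(6,6,6-trimethoxyhex-1-yn-1-yl)-1,2,3,6-tetrahydropyridine | C=CC(=C)C[C@]1(C#CCCCC(OC)(OC)OC)C(COCc2ccccc2)=CCN(C)C1 | intermediate
15 | methyl 6-[(3S)-4-[(benzyloxy)methyl]-1-methyl-3-(2-methylidenebut-3-en-1-yl)-1,2,3,6-tetrahydropyridin-3-yl]hex-5-ynoate | C=CC(=C)C[C@]1(C#CCCCC(=O)OC)C(COCc2ccccc2)=CCN(C)C1 | intermediate
16 | (14S,21S)-spiro dienone ester (rings C, D, T; C16 ketone; C17 exocyclic methylene; methyl butanoate on C12; 14-H on the C22 face) | COC(=O)CCCC1=C2[C@@H](CC1=O)C(=C)C[C@]23CN(C)CC=C3COCc4ccccc4 | intermediate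
17 | bis-borane adduct of 16 (C18–B and C16–O–B, both 9-borabicyclo[3.3.1]nonan-9-yl; C16 epimers) | COC(=O)CCCC1=C2[C@@H](CC1OB3C4CCCC3CCC4)[C@@H](CB5C6CCCC5CCC6)C[C@]27CN(C)CC=C7COCc8ccccc8 | intermediate
18 | (14S,17S,21S)-diol (C18 alcohol on the β face; C16 allylic alcohol, epimers) | COC(=O)CCCC1=C2[C@@H](CC1O)[C@@H](CO)C[C@]23CN(C)CC=C3COCc4ccccc4 | intermediate
19 | (14S,17S,21S)-C18 pivalate, C16 alcohol free (epimers) | COC(=O)CCCC1=C2[C@@H](CC1O)[C@@H](COC(=O)C(C)(C)C)C[C@]23CN(C)CC=C3COCc4ccccc4 | intermediate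
20 | (14S,17S,21S)-amino ester (C16 deoxygenated) | COC(=O)CCCC1=C2[C@@H](CC1)[C@@H](COC(=O)C(C)(C)C)C[C@]23CN(C)CC=C3COCc4ccccc4 | intermediate
21 | (14S,17S,21S)-amino acid | OC(=O)CCCC1=C2[C@@H](CC1)[C@@H](COC(=O)C(C)(C)C)C[C@]23CN(C)CC=C3COCc4ccccc4 | intermediate
22 | acid fluoride of 21 | FC(=O)CCCC1=C2[C@@H](CC1)[C@@H](COC(=O)C(C)(C)C)C[C@]23CN(C)CC=C3COCc4ccccc4 | intermediate
23 | nine-membered acylammonium enolate (zwitterion; N–C25 formed) | [O-]C1=CCCC2=C3[C@@H](CC2)[C@@H](COC(=O)C(C)(C)C)C[C@]34C[N+]1(C)CC=C4COCc5ccccc5 | intermediate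
24 | (6S,9R,14S,17S,21S)-vinyl lactam | C=C[C@]1(COCc5ccccc5)[C@H]2CCC3=C4[C@@H](CC3)[C@@H](COC(=O)C(C)(C)C)C[C@]41CN(C)C2=O | intermediate
25 | pent-1-en-3-one (ethyl vinyl ketone) | C=CC(=O)CC | starting material
26 | (6S,9R,14S,17S,21S)-(E)-enone lactam | CCC(=O)/C=C/[C@]1(COCc5ccccc5)[C@H]2CCC3=C4[C@@H](CC3)[C@@H](COC(=O)C(C)(C)C)C[C@]41CN(C)C2=O | intermediate
27 | (3S,6S,9R,14S,17S,21S)-(E)-allylic alcohol lactam | CC[C@H](O)/C=C/[C@]1(COCc5ccccc5)[C@H]2CCC3=C4[C@@H](CC3)[C@@H](COC(=O)C(C)(C)C)C[C@]41CN(C)C2=O | intermediate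
28 | (3S,6S,9R,14S,17S,21S)-dihydroxy lactam, C18 pivalate | CC[C@H](O)CC[C@]1(CO)[C@H]2CCC3=C4[C@@H](CC3)[C@@H](COC(=O)C(C)(C)C)C[C@]41CN(C)C2=O | intermediate
29 | CNP0221997.1 (3S,6S,9R,14S,17S,21S) | CC[C@H](O)CC[C@]1(CO)[C@H]2CCC3=C4[C@@H](CC3)[C@@H](CO)C[C@]41CN(C)C2 | target

Total step count: 18. Longest linear sequence: 18 steps (from compound 1).

Steps most likely to fail

1. Step 14 (Proposed new method).
   - What may go wrong: intermolecular N-acylation (oligomerisation) or dealkylative opening of the acylammonium outruns the transannular [3,3] shift.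
   - Fallback (stepwise, known reactions), setting out from amino ester 20 and coming back at lactam 24: 2,2,2-trichloroethyl chloroformate in refluxing toluene should cleave the allylic N–C4 bond (von Braun-type dealkylation) to the carbamate allylic chloride F1. LiN(SiMe3)2 then closes ring B by intramolecular SN2′ alkylation of the ester enolate (C9 to C6, chloride leaving from C4) to the carbamate ester F2. The C12=C13 tether again directs C9 to the C13 face, but C6 then depends on the rotamer about C21–C6 and would have to be checked. Zn in AcOH removes the carbamate to the secondary amine ester F3, whose C9 epimers converge on lactamisation (N–C25) on warming to 24.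

2. Step 9.
   - What may go wrong: poor facial selectivity at C14, either because the basic ring nitrogen steers the metal to the α face or because catalyst and substrate are mismatched.
   - Fallback (substrate control in place of catalyst control), setting out from enyne 15 and coming back at enone 16: BH3·SMe2 at −78 °C converts the amine into the amine–borane F4, whose bulky, non-coordinating N–BH3 group shields the C22 (α) face. Cyclisation with achiral [Rh(CO)2Cl]2 under CO should then place C15 on the face of the C6 arm to give the amine–borane enone F5. DABCO in warm toluene removes the borane and returns 16.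

3. Step 15.
   - What may go wrong: the vinyl group, flanked by two quaternary carbons, fails to enter the metathesis cycle and the partner only dimerises.
   - Fallback (carbonyl olefination in place of metathesis), setting out from vinyl lactam 24 and coming back at enone 26: Lemieux–Johnson cleavage (OsO4 cat., NaIO4, 2,6-lutidine, dioxane/H2O; the tetrasubstituted alkene is too hindered to react) gives the neopentyl aldehyde F6. Horner–Wadsworth–Emmons olefination with diethyl (2-oxobutyl)phosphonate (LiCl, DBU, MeCN) gives the E-enone 26.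

Further compounds
F1 | step 14 | carbamate allylic chloride (ring T opened at N–C4; N-methyl 2,2,2-trichloroethyl carbamate on C22; C4 chloride) | COC(=O)CCCC1=C2[C@@H](CC1)[C@@H](COC(=O)C(C)(C)C)C[C@@]2(CN(C)C(=O)OCC(Cl)(Cl)Cl)/C(COCc3ccccc3)=C\CCl
F2 | step 14 | ring-B-closed carbamate ester (C6 vinyl; C9 epimers) | C=C[C@]1(COCc5ccccc5)C(C(=O)OC)CCC3=C4[C@@H](CC3)[C@@H](COC(=O)C(C)(C)C)C[C@]41CN(C)C(=O)OCC(Cl)(Cl)Cl
F3 | step 14 | secondary amine ester (C9 epimers) | C=C[C@]1(COCc5ccccc5)C(C(=O)OC)CCC3=C4[C@@H](CC3)[C@@H](COC(=O)C(C)(C)C)C[C@]41CNC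
F4 | step 9 | amine–borane of 15 | C=CC(=C)C[C@]1(C#CCCCC(=O)OC)C(COCc2ccccc2)=CC[N+](C)([BH3-])C1
F5 | step 9 | amine–borane of 16 | COC(=O)CCCC1=C2[C@@H](CC1=O)C(=C)C[C@]23C[N+](C)([BH3-])CC=C3COCc4ccccc4
F6 | step 15 | aldehyde lactam (C5 aldehyde on C6) | O=C[C@]1(COCc5ccccc5)[C@H]2CCC3=C4[C@@H](CC3)[C@@H](COC(=O)C(C)(C)C)C[C@]41CN(C)C2=O
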